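**Plan**

- Retrosynthesis (dibenzo[b,d]furan numbering; ring A = cyclohexanone, ring B = dihydrofuran, ring C = arene): cut first the macrolactam N–C(=O) bond on the cinnamoyl side, then the C8–CH= bond of the cinnamic acid and the CH=CH bond of the acrylamide on C9b, and last the two ring-A bonds C1–C2 and C4a–C9b together.
- Enabling feature: O5–C4a–C4–C3(=O) is a β-aryloxy ketone, i.e. a 1-aryloxy-3-silyloxybuta-1,3-diene whose usually sacrificial 1-alkoxy group is the ring-B oxygen itself. C9b sits on C9a, ortho to that oxygen, so a 2-arylacrolein is held to the diene by a three-atom tether (O5, C5a, C9a).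
- Forward: ring C with a 2-propenol arm → aryl butenone ether → enal → silyl dienol ether → rings A and B closed at once by an enantioselective intramolecular [4+2] cycloaddition → Z-acrylamide carrying the spermidine chain → Z-cinnamic acid → macrolactam last.
- Stereochemistry: C9b (S) from catalyst-controlled facial selection in the cycloaddition; C4a (R) relayed by the tether (cis fusion only); both Z alkenes from stereodefined reagents (a Z-selective Horner–Wadsworth–Emmons reagent and (Z)-3-iodoacrylic acid coupled with retention).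

Key step: step 5

Remark on the chemistry: the target is taken as the (4aR,9bS), Z,Z isomer given by the SMILES; the di-Boc spermidine with a free butyl-end amine and (Z)-3-iodoacrylic acid are taken as purchasable.

**Route**

Step 1
Reactants: 1 (5-bromo-2-hydroxyphenyl)boronic acid; 2 2-bromoprop-2-en-1-ol
Product: 3 4-bromo-2-(3-hydroxyprop-1-en-2-yl)phenol
Conditions: Pd(PPh3)4 (3 mol%), K2CO3, DME/H2O, 70 °C
Reagents that add atoms: none
Why: Suzuki–Miyaura coupling in which zerovalent palladium inserts into the vinyl C–Br bond of 2 much faster than into the electron-rich aryl C–Br bond of the phenoxide of 1, so the 2-arylallyl alcohol should form with the aryl bromide intact.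

Step 2
Reactants: 3 4-bromo-2-(3-hydroxyprop-1-en-2-yl)phenol; 4 but-3-yn-2-one
Product: 5 (3E)-4-[4-bromo-2-(3-hydroxyprop-1-en-2-yl)phenoxy]but-3-en-2-one
Conditions: 1,4-diazabicyclo[2.2.2]octane (10 mol%), 4 (1.0 equiv), CH2Cl2, 0 °C
Reagents that add atoms: none
Why: Amine-catalysed oxa-Michael addition of the phenol to the ynone; the phenol is far more acidic than the allylic alcohol and should be the only oxygen engaged, giving the thermodynamically preferred E β-aryloxy enone.

Step 3
Reactants: 5 (3E)-4-[4-bromo-2-(3-hydroxyprop-1-en-2-yl)phenoxy]but-3-en-2-one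
Product: 6 2-(5-bromo-2-{[(1E)-3-oxobut-1-en-1-yl]oxy}phenyl)prop-2-enal
Conditions: MnO2 (excess), CH2Cl2, rt
Reagents that add atoms: none
Why: Allylic alcohol oxidation by MnO2 touches only the primary allylic alcohol; the vinylogous ester and the aryl bromide are inert, and the phenol is already capped so the 2-arylacrolein cannot close to a lactol.

Step 4
Reactants: 6 2-(5-bromo-2-{[(1E)-3-oxobut-1-en-1-yl]oxy}phenyl)prop-2-enal
Product: 7 2-[5-bromo-2-({(1E)-3-[(triisopropylsilyl)oxy]buta-1,3-dien-1-yl}oxy)phenyl]prop-2-enal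
Conditions: i-Pr3SiOSO2CF3, i-Pr2NEt, CH2Cl2, −60 → −40 °C; cold non-acidic work-up, crude 7 used at once
Reagents that add atoms: triisopropylsilyl trifluoromethanesulfonate CC(C)[Si](OS(=O)(=O)C(F)(F)F)(C(C)C)C(C)C
Why: Soft enolisation (silyl triflate with a hindered amine) of the methyl ketone, the only enolisable position since the 2-arylacrolein has no α-hydrogen, gives the cross-conjugated 1-aryloxy-3-silyloxydiene with the E enol ether untouched; the bulky silyl triflate, the non-nucleophilic base and the low temperature are chosen to avoid amine addition to the enal and premature cycloaddition.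

Step 5
Reactants: 7 2-[5-bromo-2-({(1E)-3-[(triisopropylsilyl)oxy]buta-1,3-dien-1-yl}oxy)phenyl]prop-2-enal
Product: 8 (4aR,9bS)-8-bromo-3-[(triisopropylsilyl)oxy]-1,2,4a,9b-tetrahydrodibenzo[b,d]furan-9b-carbaldehyde
Conditions: 3,3-diphenyl-1-(2-methylphenyl)tetrahydro-1H,3H-pyrrolo[1,2-c][1,3,2]oxazaborole (20 mol%; the enantiomer that delivers the (4aR,9bS) adduct), (CF3SO2)2NH (16 mol%), CH2Cl2 (0.02 M), −78 °C, then Et3N quench
Reagents that add atoms: none
Why: The N-protonated oxazaborolidine binds the formyl oxygen of 7 and lowers the LUMO of the 2-arylacrolein, which undergoes a concerted, asynchronous [4+2] cycloaddition with the tethered (E)-1-aryloxy-3-silyloxydiene (intramolecular Diels–Alder reaction, type 1), the CH2 terminus of the diene bonding to the CH2 terminus of the enal (C2–C1) and the oxygen-bearing diene carbon to the aryl-bearing α-carbon (C4a–C9b). The closest known reaction types are the oxazaborolidinium-catalysed enantioselective Diels–Alder additions of 2-substituted acroleins to 2-silyloxydienes and the Lewis-acid-catalysed enantioselective intramolecular Diels–Alder reactions of trienals. Ring A (here the silyl enol ether of the cyclohexanone) closes by the suprafacial union of the four diene carbons with the two alkene carbons, and ring B closes as the five-membered tether ring when C4a–C9b forms, the three-atom tether (O5, C5a, C9a) allowing only the cis ring fusion. C9b is set by the catalyst, which shields one π-face of the bound enal in the formyl C–H···O organised complex (a test run is to show the facial sense of the catalyst), and C4a follows from C9b through the tether and the E enol ether. The step needs enantiofacial control (catalyst, with the low temperature keeping the uncatalysed cyclisation silent), C=C over C=O chemoselectivity (a hetero-Diels–Alder mode would need a strained seven-membered tether ring) and regiocontrol (fixed by the tether and electronically matched, the nucleophilic diene terminus attacking the enal β-carbon).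

Step 6
Reactants: 9 tert-butyl N-(4-aminobutyl)-N-{3-[(tert-butoxycarbonyl)amino]propyl}carbamate; 10 bromoacetyl bromide
Product: 11 tert-butyl N-[4-(2-bromoacetamido)butyl]-N-{3-[(tert-butoxycarbonyl)amino]propyl}carbamate
Conditions: Et3N, CH2Cl2, −78 → 0 °C
Reagents that add atoms: none
Why: Schotten–Baumann-type N-acylation of the only free (primary, butyl-end) amine of 9 by the acid bromide at low temperature; both Boc groups should survive.

Step 7
Reactants: 11 tert-butyl N-[4-(2-bromoacetamido)butyl]-N-{3-[(tert-butoxycarbonyl)amino]propyl}carbamate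
Product: 12 diphenyl {2-[(4-{(tert-butoxycarbonyl)[3-((tert-butoxycarbonyl)amino)propyl]amino}butyl)amino]-2-oxoethyl}phosphonate
Conditions: (PhO)2P(O)H, i-Pr2NEt, CH2Cl2, 0 °C → rt
Reagents that add atoms: diphenyl phosphite O=[PH](Oc1ccccc1)Oc1ccccc1
Why: Michaelis–Becker alkylation of the diphenyl phosphite anion by the α-bromoamide should give the diaryl phosphonoacetamide needed for a Z-selective olefination.

Step 8
Reactants: 8 (4aR,9bS)-8-bromo-3-[(triisopropylsilyl)oxy]-1,2,4a,9b-tetrahydrodibenzo[b,d]furan-9b-carbaldehyde; 12 diphenyl {2-[(4-{(tert-butoxycarbonyl)[3-((tert-butoxycarbonyl)amino)propyl]amino}butyl)amino]-2-oxoethyl}phosphonate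
Product: 13 tert-butyl N-{4-[(2Z)-3-{(4aR,9bS)-8-bromo-3-[(triisopropylsilyl)oxy]-1,2,4a,9b-tetrahydrodibenzo[b,d]furan-9b-yl}prop-2-enamido]butyl}-N-{3-[(tert-butoxycarbonyl)amino]propyl}carbamate
Conditions: 12 (1.2 equiv), KN(SiMe3)2 (1.15 equiv), THF, −78 °C, then 8, −78 → −30 °C
Reagents that add atoms: none
Why: Z-selective Horner–Wadsworth–Emmons olefination with a diaryl phosphonate, whose electron-poor aryloxy groups make collapse of the kinetically formed cis-oxaphosphetane fast, so the non-enolisable aldehyde on the quaternary carbon should give the Z acrylamide; the ketone stays masked as its silyl enol ether and C4a/C9b are untouched.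

Step 9
Reactants: 13 tert-butyl N-{4-[(2Z)-3-{(4aR,9bS)-8-bromo-3-[(triisopropylsilyl)oxy]-1,2,4a,9b-tetrahydrodibenzo[b,d]furan-9b-yl}prop-2-enamido]butyl}-N-{3-[(tert-butoxycarbonyl)amino]propyl}carbamate; 14 (2Z)-3-iodoprop-2-enoic acid
Product: 16 (2Z)-3-[(4aR,9bS)-9b-{(1Z)-3-[(4-{(tert-butoxycarbonyl)[3-((tert-butoxycarbonyl)amino)propyl]amino}butyl)amino]-3-oxoprop-1-en-1-yl}-3-[(triisopropylsilyl)oxy]-1,2,4a,9b-tetrahydrodibenzo[b,d]furan-8-yl]prop-2-enoic acid, via aryl pinacol boronate 15 (not isolated)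
Conditions: bis(pinacolato)diboron, PdCl2(dppf) (5 mol%), KOAc, dioxane, 85 °C; then 14, K3PO4, H2O, 35 °C; mild acid work-up
Reagents that add atoms: bis(pinacolato)diboron CC1(C)OB(OC1(C)C)B1OC(C)(C)C(C)(C)O1
Why: Miyaura borylation of the aryl bromide followed in the same flask by Suzuki–Miyaura coupling with the vinyl iodide; oxidative addition and reductive elimination proceed with retention, so the Z geometry of 14 should be carried into the cinnamic acid at this mild temperature.

Step 10
Reactants: 16 (2Z)-3-[(4aR,9bS)-9b-{(1Z)-3-[(4-{(tert-butoxycarbonyl)[3-((tert-butoxycarbonyl)amino)propyl]amino}butyl)amino]-3-oxoprop-1-en-1-yl}-3-[(triisopropylsilyl)oxy]-1,2,4a,9b-tetrahydrodibenzo[b,d]furan-8-yl]prop-2-enoic acid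
Product: 17 bis(trifluoroacetic acid) salt of (2Z)-3-[(4aR,9bS)-9b-{(1Z)-3-({4-[(3-aminopropyl)amino]butyl}amino)-3-oxoprop-1-en-1-yl}-3-oxo-1,2,3,4,4a,9b-hexahydrodibenzo[b,d]furan-8-yl]prop-2-enoic acid
Conditions: CF3CO2H/CH2Cl2 (1:3), H2O (5 equiv), anisole, 0 °C → rt
Reagents that add atoms: trifluoroacetic acid OC(=O)C(F)(F)F
Why: Acidolysis removes both Boc groups and protodesilylates the enol ether to the ring-A ketone; the ring fusion is safe because any retro-oxa-Michael/oxa-Michael event can only re-close cis to the fixed quaternary C9b.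

Step 11
Reactants: 17 bis(trifluoroacetic acid) salt of (2Z)-3-[(4aR,9bS)-9b-{(1Z)-3-({4-[(3-aminopropyl)amino]butyl}amino)-3-oxoprop-1-en-1-yl}-3-oxo-1,2,3,4,4a,9b-hexahydrodibenzo[b,d]furan-8-yl]prop-2-enoic acid
Product: 19 CNP0415009.2 (the (4aR,9bS) cis-fused 1,2,4,4a-tetrahydrodibenzo[b,d]furan-3(9bH)-one whose C9b and C8 are bridged by (Z)-CH=CH–C(=O)–NH–(CH2)4–NH–(CH2)3–NH–C(=O)–CH=CH-(Z) with the butyl end on the C9b side), via pentafluorophenyl ester 18 (not isolated)
Conditions: C6F5OP(O)Ph2 (1.5 equiv), i-Pr2NEt, DMF, 1 mM, slow addition, 0 °C → rt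
Reagents that add atoms: pentafluorophenyl diphenylphosphinate O=P(Oc1c(F)c(F)c(F)c(F)c1F)(c1ccccc1)c1ccccc1
Why: Macrolactamisation through the pentafluorophenyl active ester under high dilution, in which the unhindered primary amine should be acylated in preference to the secondary dialkylamine (the known primary-selective acylation of spermidine by active esters), closing the 20-membered ring and leaving the central NH free.

**Compound list**

1 | (5-bromo-2-hydroxyphenyl)boronic acid | OB(O)c1cc(Br)ccc1O | starting material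
2 | 2-bromoprop-2-en-1-ol | OCC(Br)=C | starting material
3 | 4-bromo-2-(3-hydroxyprop-1-en-2-yl)phenol | C=C(CO)c1cc(Br)ccc1O | intermediate
4 | but-3-yn-2-one | CC(=O)C#C | starting material
5 | (3E)-4-[4-bromo-2-(3-hydroxyprop-1-en-2-yl)phenoxy]but-3-en-2-one | CC(=O)/C=C/Oc1ccc(Br)cc1C(=C)CO | intermediate
6 | 2-(5-bromo-2-{[(1E)-3-oxobut-1-en-1-yl]oxy}phenyl)prop-2-enal | CC(=O)/C=C/Oc1ccc(Br)cc1C(=C)C=O | intermediate
7 | 2-[5-bromo-2-({(1E)-3-[(triisopropylsilyl)oxy]buta-1,3-dien-1-yl}oxy)phenyl]prop-2-enal | C=C(O[Si](C(C)C)(C(C)C)C(C)C)/C=C/Oc1ccc(Br)cc1C(=C)C=O | intermediate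
8 | (4aR,9bS)-8-bromo-3-[(triisopropylsilyl)oxy]-1,2,4a,9b-tetrahydrodibenzo[b,d]furan-9b-carbaldehyde | O=C[C@]12CCC(O[Si](C(C)C)(C(C)C)C(C)C)=C[C@H]1Oc1ccc(Br)cc12 | intermediate
9 | tert-butyl N-(4-aminobutyl)-N-{3-[(tert-butoxycarbonyl)amino]propyl}carbamate | NCCCCN(CCCNC(=O)OC(C)(C)C)C(=O)OC(C)(C)C | starting material
10 | bromoacetyl bromide | BrCC(Br)=O | starting material
11 | tert-butyl N-[4-(2-bromoacetamido)butyl]-N-{3-[(tert-butoxycarbonyl)amino]propyl}carbamate | BrCC(=O)NCCCCN(CCCNC(=O)OC(C)(C)C)C(=O)OC(C)(C)C | intermediate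
12 | diphenyl {2-[(4-{(tert-butoxycarbonyl)[3-((tert-butoxycarbonyl)amino)propyl]amino}butyl)amino]-2-oxoethyl}phosphonate | O=C(CP(=O)(Oc1ccccc1)Oc1ccccc1)NCCCCN(CCCNC(=O)OC(C)(C)C)C(=O)OC(C)(C)C | intermediate
13 | tert-butyl N-{4-[(2Z)-3-{(4aR,9bS)-8-bromo-3-[(triisopropylsilyl)oxy]-1,2,4a,9b-tetrahydrodibenzo[b,d]furan-9b-yl}prop-2-enamido]butyl}-N-{3-[(tert-butoxycarbonyl)amino]propyl}carbamate | CC(C)(C)OC(=O)NCCCN(CCCCNC(=O)/C=C\[C@]12CCC(O[Si](C(C)C)(C(C)C)C(C)C)=C[C@H]1Oc1ccc(Br)cc12)C(=O)OC(C)(C)C | intermediate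
14 | (2Z)-3-iodoprop-2-enoic acid | OC(=O)/C=C\I | starting material
15 | pinacol boronate of 13 (4,4,5,5-tetramethyl-1,3,2-dioxaborolan-2-yl in place of Br at C8) | CC(C)(C)OC(=O)NCCCN(CCCCNC(=O)/C=C\[C@]12CCC(O[Si](C(C)C)(C(C)C)C(C)C)=C[C@H]1Oc1ccc(B3OC(C)(C)C(C)(C)O3)cc12)C(=O)OC(C)(C)C | intermediate (not isolated)
16 | (2Z)-3-[(4aR,9bS)-9b-{(1Z)-3-[(4-{(tert-butoxycarbonyl)[3-((tert-butoxycarbonyl)amino)propyl]amino}butyl)amino]-3-oxoprop-1-en-1-yl}-3-[(triisopropylsilyl)oxy]-1,2,4a,9b-tetrahydrodibenzo[b,d]furan-8-yl]prop-2-enoic acid | CC(C)(C)OC(=O)NCCCN(CCCCNC(=O)/C=C\[C@]12CCC(O[Si](C(C)C)(C(C)C)C(C)C)=C[C@H]1Oc1ccc(/C=C\C(=O)O)cc12)C(=O)OC(C)(C)C | intermediate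
17 | bis(trifluoroacetic acid) salt of (2Z)-3-[(4aR,9bS)-9b-{(1Z)-3-({4-[(3-aminopropyl)amino]butyl}amino)-3-oxoprop-1-en-1-yl}-3-oxo-1,2,3,4,4a,9b-hexahydrodibenzo[b,d]furan-8-yl]prop-2-enoic acid | NCCCNCCCCNC(=O)/C=C\[C@]12CCC(=O)C[C@H]1Oc1ccc(/C=C\C(=O)O)cc12.OC(=O)C(F)(F)F.OC(=O)C(F)(F)F | intermediate
18 | pentafluorophenyl ester of the amino acid of 17 (free base) | NCCCNCCCCNC(=O)/C=C\[C@]12CCC(=O)C[C@H]1Oc1ccc(/C=C\C(=O)Oc3c(F)c(F)c(F)c(F)c3F)cc12 | intermediate (not isolated)
19 | CNP0415009.2, (4aR,9bS), Z,Z macrocyclic bis-lactam | O=C1CC[C@]23/C=C\C(=O)NCCCCNCCCNC(=O)/C=C\c4ccc(c2c4)O[C@@H]3C1 | target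

**Step count and risks**

Total step count: 11. Longest linear sequence: 9 steps (steps 1–5 and 8–11).

The three steps most likely to fail:

1. Step 5. The cyclisation may already start during or after the enol silylation (thermally or promoted by the silyl triflate), giving racemic material before the chiral acid is engaged. Facial discrimination may also be weak because the diene is tethered to the α-aryl group of the enal, and the strong acid may strip the silyl dienol ether. The fallback uses known chemistry: an intermolecular catalytic enantioselective Diels–Alder reaction of a 1-amino-3-silyloxydiene with a 2-substituted acrolein, then acid-induced elimination and oxa-Michael closure. It sets out from 3 and comes back at 17. The phenol of 3 is protected selectively (MOMCl, K2CO3, acetone) to give 2-[5-bromo-2-(methoxymethoxy)phenyl]prop-2-en-1-ol F1, and MnO2 gives 2-[5-bromo-2-(methoxymethoxy)phenyl]prop-2-enal F2. F2 is combined with (E)-1-(dimethylamino)-3-(tert-butyldimethylsilyloxy)buta-1,3-diene and 5 mol% of the salen complex of trivalent chromium, [N,N'-bis(3,5-di-tert-butylsalicylidene)cyclohexane-1,2-diaminato]chromium hexafluoroantimonate (enantiomer chosen for the 1S adduct), in CH2Cl2 at −40 °C, which should give (1S,2S)-1-[5-bromo-2-(methoxymethoxy)phenyl]-4-[(tert-butyldimethylsilyl)oxy]-2-(dimethylamino)cyclohex-3-ene-1-carbaldehyde F3. Aqueous HCl in THF then hydrolyses the silyl enol ether, eliminates dimethylamine, removes the MOM group and lets the freed phenol add to the enone cis to the quaternary carbon, giving (4aR,9bS)-8-bromo-3-oxo-1,2,3,4,4a,9b-hexahydrodibenzo[b,d]furan-9b-carbaldehyde F4. F4 is olefinated with 12 as in step 8 to tert-butyl N-{4-[(2Z)-3-[(4aR,9bS)-8-bromo-3-oxo-1,2,3,4,4a,9b-hexahydrodibenzo[b,d]furan-9b-yl]prop-2-enamido]butyl}-N-{3-[(tert-butoxycarbonyl)amino]propyl}carbamate F5. F5 is borylated and coupled with 14 as in step 9 to (2Z)-3-[(4aR,9bS)-9b-{(1Z)-3-[(4-{(tert-butoxycarbonyl)[3-((tert-butoxycarbonyl)amino)propyl]amino}butyl)amino]-3-oxoprop-1-en-1-yl}-3-oxo-1,2,3,4,4a,9b-hexahydrodibenzo[b,d]furan-8-yl]prop-2-enoic acid F6, and CF3CO2H then gives 17.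

2. Step 11. The secondary amine may be acylated instead (16-membered tertiary lactam), or oligomers may form in place of closure on the primary amine. The fallback masks the central nitrogen through the known formaldehyde aminal of 1,3-diamines; it sets out from 17 and comes back at 19. Aqueous formaldehyde (1 equiv, pH 7) ties the primary and the central nitrogen into a 1,3-diazinane, giving (2Z)-3-[(4aR,9bS)-9b-{(1Z)-3-{[4-(1,3-diazinan-1-yl)butyl]amino}-3-oxoprop-1-en-1-yl}-3-oxo-1,2,3,4,4a,9b-hexahydrodibenzo[b,d]furan-8-yl]prop-2-enoic acid F7, in which the ring NH is the only nitrogen that can be acylated. Macrolactamisation with C6F5OP(O)Ph2 and i-Pr2NEt under high dilution gives the N,N'-methylene-bridged macrolactam F8. Hydrolysis of the aminal in aqueous AcOH/MeOH, with dimedone to trap formaldehyde, should then give 19.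

3. Step 8. The hindered aldehyde on the quaternary carbon may react slowly or with eroded Z-selectivity, giving E-acrylamide that cannot be carried on to the target. The fallback builds the Z alkene before the amide; it sets out from 8 and comes back at 13. Stork–Zhao olefination (Ph3P+CH2I I−, NaN(SiMe3)2, THF/DMPU, −78 °C) gives (4aR,9bS)-8-bromo-9b-[(Z)-2-iodoethenyl]-3-[(triisopropylsilyl)oxy]-1,2,4a,9b-tetrahydrodibenzo[b,d]furan F9. Aminocarbonylation of the vinyl iodide, which reacts far faster than the aryl bromide (Pd(PPh3)4, CO 1 atm, amine 9, Et3N, DMF, 45 °C), should proceed with retention and give 13.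

Further compounds
F1 | step 5 | 2-[5-bromo-2-(methoxymethoxy)phenyl]prop-2-en-1-ol | C=C(CO)c1cc(Br)ccc1OCOC
F2 | step 5 | 2-[5-bromo-2-(methoxymethoxy)phenyl]prop-2-enal | C=C(C=O)c1cc(Br)ccc1OCOC
F3 | step 5 | (1S,2S)-1-[5-bromo-2-(methoxymethoxy)phenyl]-4-[(tert-butyldimethylsilyl)oxy]-2-(dimethylamino)cyclohex-3-ene-1-carbaldehyde | O=C[C@]1(c2cc(Br)ccc2OCOC)CCC(O[Si](C)(C)C(C)(C)C)=C[C@@H]1N(C)C
F4 | step 5 | (4aR,9bS)-8-bromo-3-oxo-1,2,3,4,4a,9b-hexahydrodibenzo[b,d]furan-9b-carbaldehyde | O=C[C@]12CCC(=O)C[C@H]1Oc1ccc(Br)cc12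
F5 | step 5 | tert-butyl N-{4-[(2Z)-3-[(4aR,9bS)-8-bromo-3-oxo-1,2,3,4,4a,9b-hexahydrodibenzo[b,d]furan-9b-yl]prop-2-enamido]butyl}-N-{3-[(tert-butoxycarbonyl)amino]propyl}carbamate | CC(C)(C)OC(=O)NCCCN(CCCCNC(=O)/C=C\[C@]12CCC(=O)C[C@H]1Oc1ccc(Br)cc12)C(=O)OC(C)(C)C
F6 | step 5 | (2Z)-3-[(4aR,9bS)-9b-{(1Z)-3-[(4-{(tert-butoxycarbonyl)[3-((tert-butoxycarbonyl)amino)propyl]amino}butyl)amino]-3-oxoprop-1-en-1-yl}-3-oxo-1,2,3,4,4a,9b-hexahydrodibenzo[b,d]furan-8-yl]prop-2-enoic acid | CC(C)(C)OC(=O)NCCCN(CCCCNC(=O)/C=C\[C@]12CCC(=O)C[C@H]1Oc1ccc(/C=C\C(=O)O)cc12)C(=O)OC(C)(C)C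
F7 | step 11 | (2Z)-3-[(4aR,9bS)-9b-{(1Z)-3-{[4-(1,3-diazinan-1-yl)butyl]amino}-3-oxoprop-1-en-1-yl}-3-oxo-1,2,3,4,4a,9b-hexahydrodibenzo[b,d]furan-8-yl]prop-2-enoic acid | O=C(/C=C\[C@]12CCC(=O)C[C@H]1Oc1ccc(/C=C\C(=O)O)cc12)NCCCCN1CCCNC1
F8 | step 11 | N,N'-methylene-bridged macrolactam (19 with a CH2 joining the cinnamoyl amide nitrogen and the central nitrogen as a 1,3-diazinane) | O=C1CC[C@]23/C=C\C(=O)NCCCCN5CCCN(C5)C(=O)/C=C\c4ccc(c2c4)O[C@@H]3C1
F9 | step 8 | (4aR,9bS)-8-bromo-9b-[(Z)-2-iodoethenyl]-3-[(triisopropylsilyl)oxy]-1,2,4a,9b-tetrahydrodibenzo[b,d]furan | I/C=C\[C@]12CCC(O[Si](C(C)C)(C(C)C)C(C)C)=C[C@H]1Oc1ccc(Br)cc12
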